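**Plan**

1. Retrosynthesis (isochromene numbering; side chain C9 on C3, then C10, C11=C12, C13): the two O–Si bonds are cut last. The carbocycle is then cut at C4a=C5 and C7–C8 into 3-hydroxybutan-2-one and a 6-substituted 4-oxo-4H-pyran-3-carbaldehyde. The pyranone is cut at O2–C1/C4a–C8a (acylketene + 3-aminoacrolein), then C3–C4 (Claisen), C9–C10 (aldol) and C11=C12 (Wittig).
2. Enabling feature: in the ring C4a–C5–C6–C7–C8–C8a, the unit C4a=C5–C6=O is a vinylogous γ-pyrone, i.e. the dehydrated aldol of a methyl ketone on the pyranone carbonyl C4a. The unit C6(=O)–C7(OH)(CH3)–C8H(OH) is the aldol of an acetoin enediolate with an aldehyde C8 on C8a. Acetoin is thus a 1,3-dinucleophile (C7, C5) and the formylpyranone a 1,3-dielectrophile (C8, C4a).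
3. Forward order: side chain (C13, then C11=C12, then C9–C10), then the pyran ring, then the carbocycle in one flask, then desilylation.
4. Stereochemistry: C13 comes from (S)-2-methylbutan-1-ol and the E-alkene from a stabilised ylide. C9/C10 and C7/C8 each come from a catalyst-controlled syn aldol of a tetrasubstituted Z-zinc enediolate; both donors are racemic, and their stereocentre is erased on enolisation.

Key step: step 8

In each of steps 4 and 8, the ProPhenol antipode that furnishes the drawn diol is the one used. (ProPhenol = 2,6-bis[[2-(hydroxydiphenylmethyl)pyrrolidin-1-yl]methyl]-4-methylphenol.)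

**Route**

Step 1
Reactants: 1 (S)-2-methylbutan-1-ol
Product: 2 (S)-2-methylbutanal
Conditions: TEMPO (cat.), PhI(OAc)2, CH2Cl2, 0 °C → rt; solution used directly
Reagents that add atoms: none
Why: TEMPO/iodine(III) oxidation of a primary alcohol stops at the aldehyde under neutral conditions, so the α-stereocentre should not epimerise.

Step 2
Reactants: 2 (S)-2-methylbutanal, 3 2-(triphenylphosphoranylidene)propanal
Product: 4 (2E,4S)-2,4-dimethylhex-2-enal
Conditions: CH2Cl2, 40 °C
Reagents that add atoms: none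
Why: Wittig olefination with a stabilised formyl ylide should give the E-trisubstituted enal under neutral conditions that leave C4 untouched.

Step 3
Reactants: 5 2-hydroxypropanamide (racemic lactamide), 6 2,5-dimethoxytetrahydrofuran
Product: 7 2-hydroxy-1-(1H-pyrrol-1-yl)propan-1-one (racemic)
Conditions: AcOH, 90 °C
Reagents that add atoms: none
Why: Clauson–Kaas pyrrole synthesis on the primary amide nitrogen gives the N-acylpyrrole, a ketone-like acyl donor; the racemate suffices because the stereocentre is erased in step 4.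

Step 4
Reactants: 7 2-hydroxy-1-(1H-pyrrol-1-yl)propan-1-one (1.5 equiv), 4 (2E,4S)-2,4-dimethylhex-2-enal
Product: 8 (2S,3R,4E,6S)-2,3-dihydroxy-2,4,6-trimethyl-1-(1H-pyrrol-1-yl)oct-4-en-1-one
Conditions: ProPhenol (10 mol%; enantiomer chosen for the drawn configuration), Et2Zn (20 mol%), 4 Å MS, THF, −20 → 0 °C
Reagents that add atoms: none
Why: Proposed new method: the dinuclear zinc complex should convert both enantiomers of 7 into one bridging Z-zinc enediolate, which adds to the zinc-bound aldehyde through a closed transition state, so the catalyst pocket sets C9 (S) and C10 (R) and the Z-geometry makes the diol syn; the closest known reaction types are the zinc–ProPhenol direct aldol of unbranched α-hydroxy N-acylpyrroles (syn-1,2-diols) and zinc-catalysed direct aldols of α-methyl-α-hydroxy aryl ketones that form tertiary carbinols.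

Step 5
Reactants: 8 (2S,3R,4E,6S)-2,3-dihydroxy-2,4,6-trimethyl-1-(1H-pyrrol-1-yl)oct-4-en-1-one
Product: 9 (2S,3R,4E,6S)-2,4,6-trimethyl-1-(1H-pyrrol-1-yl)-2,3-bis(triethylsilyloxy)oct-4-en-1-one
Conditions: TESOTf (2.5 equiv), 2,6-lutidine, CH2Cl2, −78 → 0 °C; aq. NaHCO3
Reagents that add atoms: triethylsilyl trifluoromethanesulfonate, CC[Si](CC)(CC)OS(=O)(=O)C(F)(F)F
Why: Silyl triflate with a hindered pyridine base silylates secondary and tertiary alcohols alike, and the acylpyrrole is inert to it.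

Step 6
Reactants: 9 (2S,3R,4E,6S)-2,4,6-trimethyl-1-(1H-pyrrol-1-yl)-2,3-bis(triethylsilyloxy)oct-4-en-1-one, 10 tert-butyl acetate
Product: 11 tert-butyl (4S,5R,6E,8S)-4,6,8-trimethyl-3-oxo-4,5-bis(triethylsilyloxy)dec-6-enoate
Conditions: 10 (3 equiv), LDA, THF, −78 °C; then 9, −78 → −30 °C; aq. NH4Cl
Reagents that add atoms: none
Why: Crossed Claisen condensation of the ester enolate with the N-acylpyrrole should stop at the β-keto ester because the pyrrole carbinolate collapses only on work-up, and the quaternary α-carbon cannot epimerise.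

Step 7
Reactants: 11 tert-butyl (4S,5R,6E,8S)-4,6,8-trimethyl-3-oxo-4,5-bis(triethylsilyloxy)dec-6-enoate, 12 (E)-3-(dimethylamino)prop-2-enal (3 equiv)
Product: 14 6-[(2S,3R,4E,6S)-4,6-dimethyl-2,3-bis(triethylsilyloxy)oct-4-en-2-yl]-4-oxo-4H-pyran-3-carbaldehyde, via acylketene 13 (not isolated)
Conditions: PhMe, 110 °C, Ar stream; then AcOH (cat.), rt
Reagents that add atoms: none
Why: Thermal loss of tert-butanol gives the acylketene, which should be acylated at its ketene carbon by the nucleophilic α-carbon of the push–pull enamine and then close through the enol oxygen (acylketene–enamine formal [4+2]); loss of dimethylamine aromatises to the γ-pyranone.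

Step 8
Reactants: 14 6-[(2S,3R,4E,6S)-4,6-dimethyl-2,3-bis(triethylsilyloxy)oct-4-en-2-yl]-4-oxo-4H-pyran-3-carbaldehyde, 15 3-hydroxybutan-2-one (racemic acetoin, 1.5 equiv)
Product: 18 (7S,8R)-3-[(2S,3R,4E,6S)-4,6-dimethyl-2,3-bis(triethylsilyloxy)oct-4-en-2-yl]-7,8-dihydroxy-7-methyl-7,8-dihydro-6H-isochromen-6-one, via aldol adduct 16 (not isolated), via 4a-hydroxy ketone 17 (not isolated)
Conditions: ProPhenol (15 mol%; enantiomer chosen for the 7S,8R configuration of 18), Et2Zn (30 mol%), 4 Å MS, THF, −20 °C; then CH2Cl2, TiCl4 (4 equiv), Et3N (8 equiv), −78 → 0 °C, same flask; aq. citric acid work-up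
Reagents that add atoms: none
Why: Proposed new method: the zinc complex turns both enantiomers of 15 into one bridging Z-zinc enediolate, which adds through a closed, metal-bridged transition state to the zinc-bound aldehyde of 14 to form C7–C8 (16); TiCl4/Et3N then enolises the only enolisable position left (the C5 methyl, C7 now being quaternary) and the titanium enolate, held in the O8–Ti–O=C4a chelate, adds 1,2 to the pyranone carbonyl (17), whose 4H-pyran-4-ol loses water on acidic work-up to give C4a=C5. The closest known reaction types are zinc-catalysed direct aldols of α-hydroxy ketones to syn-1,2-diols (including α-methyl donors that give tertiary carbinols) and TiCl4/amine aldol condensations; their merger into an α,α'-annulation ([3+3]) of a ketone onto a 3-formyl-4-pyranone is new. The carbocycle closes by a 6-(enolexo)-exo-trig aldol addition followed by pyrylium-type (E1cB) dehydration. The absolute configuration at C7 (S) and C8 (R) should come from the chiral pocket of the catalyst, the side-chain stereocentres being too remote to matter; the relative configuration (syn in the open chain, trans-diol on the ring) comes from the Z-enediolate geometry in the closed transition state. The step needs C7 to react before C5 (secured by chelated enediolate formation at the hydroxylated carbon), the aldehyde to react before the pyranone carbonyl or the conjugate position C1 (it is the most electrophilic, metal-bound site), and ring closure at C4a and not C1 (the s-trans unit C1=C8a–C4a=O cannot receive a metal-bridged enolate at C1, while the chelate holds C5 over C4a). The product is a vinylogous γ-pyrone, so the dehydration should be irreversible and pull the sequence forward.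

Step 9
Reactants: 18 (7S,8R)-3-[(2S,3R,4E,6S)-4,6-dimethyl-2,3-bis(triethylsilyloxy)oct-4-en-2-yl]-7,8-dihydroxy-7-methyl-7,8-dihydro-6H-isochromen-6-one
Product: 19 (7S,8R)-3-[(2S,3R,4E,6S)-2,3-dihydroxy-4,6-dimethyloct-4-en-2-yl]-7,8-dihydroxy-7-methyl-7,8-dihydro-6H-isochromen-6-one
Conditions: HF·pyridine, pyridine, THF, 0 °C → rt
Reagents that add atoms: none
Why: Buffered fluoride desilylation removes both triethylsilyl ethers without base or strong acid, which spares the allylic C10 and C8 carbinols and the α-ketol.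

**Compound list**

1 | (S)-2-methylbutan-1-ol | CC[C@H](C)CO | starting material
2 | (S)-2-methylbutanal | CC[C@H](C)C=O | intermediate
3 | 2-(triphenylphosphoranylidene)propanal | CC(C=O)=P(c1ccccc1)(c1ccccc1)c1ccccc1 | starting material
4 | (2E,4S)-2,4-dimethylhex-2-enal | CC[C@H](C)/C=C(\C)C=O | intermediate
5 | 2-hydroxypropanamide (racemic lactamide) | CC(O)C(N)=O | starting material
6 | 2,5-dimethoxytetrahydrofuran | COC1CCC(OC)O1 | starting material
7 | 2-hydroxy-1-(1H-pyrrol-1-yl)propan-1-one (racemic) | CC(O)C(=O)n1cccc1 | intermediate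
8 | (2S,3R,4E,6S)-2,3-dihydroxy-2,4,6-trimethyl-1-(1H-pyrrol-1-yl)oct-4-en-1-one | CC[C@H](C)/C=C(\C)[C@@H](O)[C@](C)(O)C(=O)n1cccc1 | intermediate
9 | (2S,3R,4E,6S)-2,4,6-trimethyl-1-(1H-pyrrol-1-yl)-2,3-bis(triethylsilyloxy)oct-4-en-1-one | CC[C@H](C)/C=C(\C)[C@@H](O[Si](CC)(CC)CC)[C@](C)(O[Si](CC)(CC)CC)C(=O)n1cccc1 | intermediate
10 | tert-butyl acetate | CC(=O)OC(C)(C)C | starting material
11 | tert-butyl (4S,5R,6E,8S)-4,6,8-trimethyl-3-oxo-4,5-bis(triethylsilyloxy)dec-6-enoate | CC[C@H](C)/C=C(\C)[C@@H](O[Si](CC)(CC)CC)[C@](C)(O[Si](CC)(CC)CC)C(=O)CC(=O)OC(C)(C)C | intermediate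
12 | (E)-3-(dimethylamino)prop-2-enal | CN(C)/C=C/C=O | starting material
13 | (4S,5R,6E,8S)-4,6,8-trimethyl-4,5-bis(triethylsilyloxy)deca-1,6-diene-1,3-dione (acylketene) | CC[C@H](C)/C=C(\C)[C@@H](O[Si](CC)(CC)CC)[C@](C)(O[Si](CC)(CC)CC)C(=O)C=C=O | intermediate
14 | 6-[(2S,3R,4E,6S)-4,6-dimethyl-2,3-bis(triethylsilyloxy)oct-4-en-2-yl]-4-oxo-4H-pyran-3-carbaldehyde | CC[C@H](C)/C=C(\C)[C@@H](O[Si](CC)(CC)CC)[C@](C)(O[Si](CC)(CC)CC)C1=CC(=O)C(C=O)=CO1 | intermediate
15 | 3-hydroxybutan-2-one (racemic acetoin) | CC(O)C(C)=O | starting material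
16 | 2-[(2S,3R,4E,6S)-4,6-dimethyl-2,3-bis(triethylsilyloxy)oct-4-en-2-yl]-5-[(1R,2S)-1,2-dihydroxy-2-methyl-3-oxobutyl]-4H-pyran-4-one | CC[C@H](C)/C=C(\C)[C@@H](O[Si](CC)(CC)CC)[C@](C)(O[Si](CC)(CC)CC)C1=CC(=O)C(=CO1)[C@@H](O)[C@](C)(O)C(C)=O | intermediate
17 | (7S,8R)-3-[(2S,3R,4E,6S)-4,6-dimethyl-2,3-bis(triethylsilyloxy)oct-4-en-2-yl]-4a,7,8-trihydroxy-7-methyl-4a,5,7,8-tetrahydro-6H-isochromen-6-one (either configuration at C4a) | CC[C@H](C)/C=C(\C)[C@@H](O[Si](CC)(CC)CC)[C@](C)(O[Si](CC)(CC)CC)C1=CC2(O)CC(=O)[C@@](C)(O)[C@H](O)C2=CO1 | intermediate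
18 | (7S,8R)-3-[(2S,3R,4E,6S)-4,6-dimethyl-2,3-bis(triethylsilyloxy)oct-4-en-2-yl]-7,8-dihydroxy-7-methyl-7,8-dihydro-6H-isochromen-6-one | CC[C@H](C)/C=C(\C)[C@@H](O[Si](CC)(CC)CC)[C@](C)(O[Si](CC)(CC)CC)C1=CC2=CC(=O)[C@@](C)(O)[C@H](O)C2=CO1 | intermediate
19 | (7S,8R)-3-[(2S,3R,4E,6S)-2,3-dihydroxy-4,6-dimethyloct-4-en-2-yl]-7,8-dihydroxy-7-methyl-7,8-dihydro-6H-isochromen-6-one | CC[C@H](C)/C=C(\C)[C@@H](O)[C@](C)(O)C1=CC2=CC(=O)[C@@](C)(O)[C@H](O)C2=CO1 | target

**Step count**

Total: 9 steps. Longest linear sequence: 8 steps (1, 2, 4, 5, 6, 7, 8, 9).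

**Steps most likely to fail**

Step 8. The enediolate may add in conjugate fashion at C1 of the formylpyranone with ring opening, the tertiary aldolate may undergo retro-aldol and lose diastereoselectivity, or the second enolate may close on C1 and not on C4a. The fallback makes the two bonds separately with known chemistry, setting out from 14 and returning at 18. Compound 14 is treated with tin(II) but-2-ene-2,3-diolate F1, generated from butane-2,3-dione and activated tin in THF at −78 °C. This is a known syn-selective enediolate aldol without reagent control, and it should give 16 together with its (1S,2R) diastereomer F2. Because the side chain is enantiopure, the two are diastereomers and are separated by chromatography. Pure 16 is then cyclised with TiCl4/Et3N (CH2Cl2, −78 → 0 °C) and dehydrated on acidic work-up, which rejoins the route at 18.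

Step 4. Enolisation of the α-branched donor may be slow, and the tetrasubstituted enediolate may add to the hindered enal with poor facial selectivity or revert by retro-aldol. The fallback sets the C9/C10 diol by known reagent-controlled chemistry, setting out from 4 and returning at 11. Wittig olefination of 4 with ethyl 2-(triphenylphosphoranylidene)propanoate gives ethyl (2E,4E,6S)-2,4,6-trimethylocta-2,4-dienoate F3, and DIBAL-H reduction gives (2E,4E,6S)-2,4,6-trimethylocta-2,4-dien-1-ol F4. Sharpless asymmetric epoxidation (Ti(OiPr)4, D-(−)-diethyl tartrate, tBuOOH) touches only the allylic alkene and gives [(2R,3R)-2-methyl-3-[(2E,4S)-4-methylhex-2-en-2-yl]oxiran-2-yl]methanol F5. Pd(0)-catalysed insertion of CO2 into the vinyl epoxide (double inversion at the allylic carbon, net retention) gives the cyclic carbonate of the syn-diol, (4R,5R)-4-(hydroxymethyl)-4-methyl-5-[(2E,4S)-4-methylhex-2-en-2-yl]-1,3-dioxolan-2-one F6. K2CO3/MeOH gives (2R,3R,4E,6S)-2,4,6-trimethyloct-4-ene-1,2,3-triol F7, and TESOTf/2,6-lutidine gives (2R,3R,4E,6S)-2,4,6-trimethyl-1,2,3-tris(triethylsilyloxy)oct-4-ene F8. Swern conditions convert the primary silyl ether directly into (2S,3R,4E,6S)-2,4,6-trimethyl-2,3-bis(triethylsilyloxy)oct-4-enal F9. Addition of the lithium enolate of 10 gives tert-butyl (6E,8S)-3-hydroxy-4,6,8-trimethyl-4,5-bis(triethylsilyloxy)dec-6-enoate F10 (C3 epimers, side-chain configuration as in 11), and Dess–Martin oxidation returns 11.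

Step 7. The acylketene may be attacked by the carbonyl oxygen of the vinylogous formamide instead of its α-carbon, or be captured by the dimethylamine that is released. The fallback uses an enol ether, setting out from 11 and returning at 14. Compound 11 is heated with 1,3,3-trimethoxypropene (PhMe, 110 °C), so that acylketene 13 is trapped in a hetero-Diels–Alder reaction as 3-(dimethoxymethyl)-2-methoxy-6-[(2S,3R,4E,6S)-4,6-dimethyl-2,3-bis(triethylsilyloxy)oct-4-en-2-yl]-2,3-dihydro-4H-pyran-4-one F11. PPTS expels methanol to give 5-(dimethoxymethyl)-2-[(2S,3R,4E,6S)-4,6-dimethyl-2,3-bis(triethylsilyloxy)oct-4-en-2-yl]-4H-pyran-4-one F12, and brief treatment with PPTS in wet acetone hydrolyses the acetal to 14.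

**Further compounds**

F1 | step 8 | tin(II) but-2-ene-2,3-diolate | CC1=C(C)O[Sn]O1
F2 | step 8 | 2-[(2S,3R,4E,6S)-4,6-dimethyl-2,3-bis(triethylsilyloxy)oct-4-en-2-yl]-5-[(1S,2R)-1,2-dihydroxy-2-methyl-3-oxobutyl]-4H-pyran-4-one | CC[C@H](C)/C=C(\C)[C@@H](O[Si](CC)(CC)CC)[C@](C)(O[Si](CC)(CC)CC)C1=CC(=O)C(=CO1)[C@H](O)[C@@](C)(O)C(C)=O
F3 | step 4 | ethyl (2E,4E,6S)-2,4,6-trimethylocta-2,4-dienoate | CC[C@H](C)/C=C(\C)/C=C(\C)C(=O)OCC
F4 | step 4 | (2E,4E,6S)-2,4,6-trimethylocta-2,4-dien-1-ol | CC[C@H](C)/C=C(\C)/C=C(\C)CO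
F5 | step 4 | [(2R,3R)-2-methyl-3-[(2E,4S)-4-methylhex-2-en-2-yl]oxiran-2-yl]methanol | CC[C@H](C)/C=C(\C)[C@@H]1[C@@](C)(CO)O1
F6 | step 4 | (4R,5R)-4-(hydroxymethyl)-4-methyl-5-[(2E,4S)-4-methylhex-2-en-2-yl]-1,3-dioxolan-2-one | CC[C@H](C)/C=C(\C)[C@H]1OC(=O)O[C@]1(C)CO
F7 | step 4 | (2R,3R,4E,6S)-2,4,6-trimethyloct-4-ene-1,2,3-triol | CC[C@H](C)/C=C(\C)[C@@H](O)[C@](C)(O)CO
F8 | step 4 | (2R,3R,4E,6S)-2,4,6-trimethyl-1,2,3-tris(triethylsilyloxy)oct-4-ene | CC[C@H](C)/C=C(\C)[C@@H](O[Si](CC)(CC)CC)[C@](C)(O[Si](CC)(CC)CC)CO[Si](CC)(CC)CC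
F9 | step 4 | (2S,3R,4E,6S)-2,4,6-trimethyl-2,3-bis(triethylsilyloxy)oct-4-enal | CC[C@H](C)/C=C(\C)[C@@H](O[Si](CC)(CC)CC)[C@](C)(O[Si](CC)(CC)CC)C=O
F10 | step 4 | tert-butyl (6E,8S)-3-hydroxy-4,6,8-trimethyl-4,5-bis(triethylsilyloxy)dec-6-enoate (C3 epimers, side-chain configuration as in 11) | CC[C@H](C)/C=C(\C)[C@@H](O[Si](CC)(CC)CC)[C@](C)(O[Si](CC)(CC)CC)C(O)CC(=O)OC(C)(C)C
F11 | step 7 | 3-(dimethoxymethyl)-2-methoxy-6-[(2S,3R,4E,6S)-4,6-dimethyl-2,3-bis(triethylsilyloxy)oct-4-en-2-yl]-2,3-dihydro-4H-pyran-4-one | CC[C@H](C)/C=C(\C)[C@@H](O[Si](CC)(CC)CC)[C@](C)(O[Si](CC)(CC)CC)C1=CC(=O)C(C(OC)OC)C(OC)O1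
F12 | step 7 | 5-(dimethoxymethyl)-2-[(2S,3R,4E,6S)-4,6-dimethyl-2,3-bis(triethylsilyloxy)oct-4-en-2-yl]-4H-pyran-4-one | CC[C@H](C)/C=C(\C)[C@@H](O[Si](CC)(CC)CC)[C@](C)(O[Si](CC)(CC)CC)C1=CC(=O)C(C(OC)OC)=CO1
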